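**Strategy.** Ring C of the upper flavan (O1, C8a, C4a, C4, C3, C2) has a bare C3 methylene and its ring A lacks a 5-oxygen, so this unit is a masked (E)-4-benzyloxy-2-hydroxycinnamaldehyde. The interflavan bond C4(upper)–C8(lower) is therefore made first. A chiral secondary amine moves the C8 aryl group of perbenzylated epigallocatechin-8-boronic acid from boron to the enal β-carbon, and the freed aldehyde is trapped by the ortho phenol as a chroman-2-ol (O1–C2 bond). That single operation sets C4 and closes ring C. The lactol then serves as a C2 oxocarbenium precursor for trans-selective arylation, and hydrogenolysis finishes the synthesis.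

Key step: step 6

Remark on the chemistry: the sense of induction in step 6 is assigned from the usual face-shielding model of prolinol silyl ether iminium ions. The (R)-amine is expected to give 4R; if a model run shows the opposite sense, the (S)-amine is used with no other change.

Shorthand in names: "hexa-O-benzyl-epigallocatechin-8-yl" = (2R,3R)-3,5,7-tris(benzyloxy)-2-[3,4,5-tris(benzyloxy)phenyl]chroman-8-yl.

Step 1
Reactants: 1 (−)-epigallocatechin
Product: 2 (2R,3R)-5,7-bis(benzyloxy)-2-[3,4,5-tris(benzyloxy)phenyl]chroman-3-ol (penta-O-benzyl-epigallocatechin, 3-OH free)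
Conditions: BnBr (5.5 equiv), K2CO3 (6 equiv), degassed DMF, Ar, 0 °C → rt
Reagents that add atoms: benzyl bromide, BrCc1ccccc1
Why: Williamson etherification in which carbonate deprotonates only the five phenols and leaves the secondary 3-OH alone, while exclusion of air and low temperature protect the pyrogallol ring and the C2 configuration; no stereocentre is touched.

Step 2
Reactants: 2 penta-O-benzyl-epigallocatechin
Product: 3 (2R,3R)-5,7-bis(benzyloxy)-8-bromo-2-[3,4,5-tris(benzyloxy)phenyl]chroman-3-ol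
Conditions: NBS (1.0 equiv), CH2Cl2, −78 °C → rt
Reagents that add atoms: N-bromosuccinimide, O=C1CCC(=O)N1Br
Why: electrophilic aromatic bromination of the phloroglucinol-type ring A, by far the most electron-rich arene present, is expected at C8 (the site at which perbenzylated flavan-3-ols with a free 3-OH are brominated), and one equivalent at low temperature should stop at the monobromide.

Step 3
Reactants: 3 8-bromo-penta-O-benzyl-epigallocatechin
Product: 4 (2R,3R)-3,5,7-tris(benzyloxy)-8-bromo-2-[3,4,5-tris(benzyloxy)phenyl]chroman (8-bromo-hexa-O-benzyl-epigallocatechin)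
Conditions: NaH (1.5 equiv), BnBr (1.5 equiv), Bu4NI (cat.), DMF, 0 °C → rt
Reagents that add atoms: benzyl bromide, BrCc1ccccc1
Why: Williamson etherification of the secondary alkoxide removes the only acidic proton before the organolithium step; the aryl bromide and both stereocentres are inert to NaH at this temperature.

Step 4
Reactants: 4 8-bromo-hexa-O-benzyl-epigallocatechin
Product: 7 hexa-O-benzyl-epigallocatechin-8-boronic acid, via 8-lithio arene 5 (not isolated), via lithium aryl(triisopropoxy)borate 6 (not isolated)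
Conditions: n-BuLi (1.1 equiv), THF, −78 °C; B(Oi-Pr)3 (3 equiv), −78 → 0 °C; 1 M aq HCl to pH 6, 0 °C
Reagents that add atoms: triisopropyl borate, CC(C)OB(OC(C)C)OC(C)C; water, O
Why: bromine–lithium exchange at −78 °C outruns benzylic deprotonation, the aryllithium is trapped by the borate, and near-neutral hydrolysis should release the boronic acid with little protodeboronation, the boron sitting exactly where bromine was (C8).

Step 5
Reactants: 8 4-(benzyloxy)-2-hydroxybenzaldehyde
Product: 9 (E)-3-[4-(benzyloxy)-2-hydroxyphenyl]prop-2-enal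
Conditions: Ph3P=CHCHO (1.15 equiv), toluene, 80 °C
Reagents that add atoms: (triphenylphosphoranylidene)acetaldehyde, O=CC=P(c1ccccc1)(c1ccccc1)c1ccccc1
Why: Wittig olefination with a stabilised ylide gives the E-enal and tolerates the free phenol, and the small excess of ylide limits a second homologation to the dienal.

Step 6
Reactants: 7 hexa-O-benzyl-epigallocatechin-8-boronic acid (limiting); 9 (E)-3-[4-(benzyloxy)-2-hydroxyphenyl]prop-2-enal (1.5 equiv)
Product: 12 (4R)-7-(benzyloxy)-4-(hexa-O-benzyl-epigallocatechin-8-yl)chroman-2-ol (C2 anomer mixture), via iminium boronate 10 (not isolated), via 3,3-diarylpropanal 11 (not isolated)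
Conditions: (R)-α,α-diphenylprolinol trimethylsilyl ether (20 mol %), toluene, H2O (2 equiv), rt
Reagents that add atoms: water, O (its oxygen ends at C2 after iminium hydrolysis)
Why: The enal condenses with the amine to an E-iminium ion, the ortho phenol binds the boronic acid as a tetracoordinate boronate (10), and the electron-rich C8 aryl group migrates from boron to the β-carbon through a six-membered transition state, after which hydrolysis frees aldehyde 11 and the catalyst. The closest known reaction type is the amine-catalysed, phenol-directed 1,4-addition of boronic acids to 2-hydroxycinnamaldehydes (a conjugate Petasis-type transfer), applied here to a more hindered but more electron-rich, hence better migrating, 2,6-dioxygenated aryl group. Ring C closes by 6-exo-trig addition of the phenol oxygen O1 to the C2 aldehyde (hemiacetalisation), which also withdraws the aldehyde from further iminium chemistry. The new stereocentre C4 is set by the catalyst, whose diphenyl(silyloxy)methyl group shields one face of the iminium ion so that the tethered boronate delivers the aryl group to the open face (4R expected with the R amine), while C2 is deliberately left as an anomer mixture. The step needs β-carbon over carbonyl-carbon selectivity and C8 over C6 regiochemistry: the E-alkene keeps the phenoxide-bound boron within reach of the β-carbon only, and boron occupies the carbon that carried bromine. The epigallocatechin stereocentres are remote from C4, so catalyst control should override any substrate bias.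

Step 7
Reactants: 12 (4R)-7-(benzyloxy)-4-(hexa-O-benzyl-epigallocatechin-8-yl)chroman-2-ol
Product: 13 (4R)-7-(benzyloxy)-4-(hexa-O-benzyl-epigallocatechin-8-yl)chroman-2-yl acetate (C2 anomer mixture)
Conditions: Ac2O (3 equiv), pyridine (5 equiv), DMAP (5 mol %), CH2Cl2, 0 °C → rt
Reagents that add atoms: acetic anhydride, CC(=O)OC(C)=O
Why: DMAP-catalysed acylation of the hemiacetal hydroxyl (the closed chroman-2-ol form is strongly favoured over the open hydroxy aldehyde) installs a leaving group that ionises cleanly; C4 is not affected.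

Step 8
Reactants: 14 4-(benzyloxy)phenylboronic acid
Product: 15 potassium [4-(benzyloxy)phenyl]trifluoroborate
Conditions: KHF2 (4 equiv), MeOH/H2O, rt; recrystallisation from acetone/Et2O
Reagents that add atoms: potassium hydrogen difluoride, F.[F-].[K+]
Why: fluoride exchange at boron converts the boronic acid into the crystalline, bench-stable trifluoroborate, whose ipso carbon is a much stronger nucleophile than that of a simple aryl ether.

Step 9
Reactants: 13 chroman-2-yl acetate; 15 potassium [4-(benzyloxy)phenyl]trifluoroborate (3 equiv)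
Product: 17 (2S,4R)-7-(benzyloxy)-2-[4-(benzyloxy)phenyl]-4-(hexa-O-benzyl-epigallocatechin-8-yl)chroman (octa-O-benzyl target, 2,4-trans), via C2 oxocarbenium ion 16 (not isolated)
Conditions: BF3·OEt2 (3 equiv), MeCN/CH2Cl2 (1:1), −40 → 0 °C
Reagents that add atoms: none
Why: Lewis-acid-promoted addition of an organotrifluoroborate to an acetal-derived oxocarbenium ion: BF3 ionises the anomeric acetate to cation 16, which is captured at the ipso carbon of the aryltrifluoroborate with loss of boron, and C2 is set by the substrate because the nucleophile enters pseudo-axially on the face opposite the bulky C4 aryl group (the other face demands a 1,3-diaxial approach), giving the 2,4-trans (2S) isomer; low temperature and excess borate should suppress Friedel–Crafts capture by C6 of the lower ring A and acidolysis of the C4–C8 bond.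

Step 10
Reactants: 17 octa-O-benzyl target
Product: 18 (2R,3R)-8-[(2S,4R)-7-hydroxy-2-(4-hydroxyphenyl)chroman-4-yl]-2-(3,4,5-trihydroxyphenyl)chroman-3,5,7-triol (target CNP0220331.1)
Conditions: H2 (1 atm), Pd(OH)2 on carbon (20 wt %), THF/MeOH (1:1), rt; filtration and concentration under Ar
Reagents that add atoms: none
Why: catalytic hydrogenolysis cleaves all eight O-benzyl groups, which react much faster than the two cyclic benzylic C2–O1 bonds or the diarylmethine C4–H, so the reaction is stopped at complete debenzylation with every stereocentre untouched.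

**Compound list**

1 | (−)-epigallocatechin, (2R,3R) | Oc1cc(O)c2c(c1)O[C@H](c1cc(O)c(O)c(O)c1)[C@H](O)C2 | starting material
2 | (2R,3R)-5,7-bis(benzyloxy)-2-[3,4,5-tris(benzyloxy)phenyl]chroman-3-ol | C(c3ccccc3)Oc1cc(OCc3ccccc3)c2c(c1)O[C@H](c1cc(OCc3ccccc3)c(OCc3ccccc3)c(OCc3ccccc3)c1)[C@H](O)C2 | intermediate
3 | (2R,3R)-5,7-bis(benzyloxy)-8-bromo-2-[3,4,5-tris(benzyloxy)phenyl]chroman-3-ol | Brc1c(OCc3ccccc3)cc(OCc3ccccc3)c2c1O[C@H](c1cc(OCc3ccccc3)c(OCc3ccccc3)c(OCc3ccccc3)c1)[C@H](O)C2 | intermediate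
4 | (2R,3R)-3,5,7-tris(benzyloxy)-8-bromo-2-[3,4,5-tris(benzyloxy)phenyl]chroman | Brc1c(OCc3ccccc3)cc(OCc3ccccc3)c2c1O[C@H](c1cc(OCc3ccccc3)c(OCc3ccccc3)c(OCc3ccccc3)c1)[C@H](OCc1ccccc1)C2 | intermediate
5 | hexa-O-benzyl-epigallocatechin-8-yllithium | [Li]c1c(OCc3ccccc3)cc(OCc3ccccc3)c2c1O[C@H](c1cc(OCc3ccccc3)c(OCc3ccccc3)c(OCc3ccccc3)c1)[C@H](OCc1ccccc1)C2 | intermediate (not isolated)
6 | lithium (hexa-O-benzyl-epigallocatechin-8-yl)triisopropoxyborate | [Li+].CC(C)O[B-](OC(C)C)(OC(C)C)c1c(OCc3ccccc3)cc(OCc3ccccc3)c2c1O[C@H](c1cc(OCc3ccccc3)c(OCc3ccccc3)c(OCc3ccccc3)c1)[C@H](OCc1ccccc1)C2 | intermediate (not isolated)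
7 | hexa-O-benzyl-epigallocatechin-8-boronic acid | OB(O)c1c(OCc3ccccc3)cc(OCc3ccccc3)c2c1O[C@H](c1cc(OCc3ccccc3)c(OCc3ccccc3)c(OCc3ccccc3)c1)[C@H](OCc1ccccc1)C2 | intermediate
8 | 4-(benzyloxy)-2-hydroxybenzaldehyde | O=Cc1ccc(OCc2ccccc2)cc1O | starting material
9 | (E)-3-[4-(benzyloxy)-2-hydroxyphenyl]prop-2-enal | O=C/C=C/c1ccc(OCc2ccccc2)cc1O | intermediate
10 | zwitterionic E-iminium ion of 9 with the (R)-amine, its phenoxide oxygen bound to the boron of 7 as an aryl(dihydroxy)boronate | O[B-](O)(Oc1cc(OCc2ccccc2)ccc1/C=C/C=[N+]1\CCC[C@@H]1C(O[Si](C)(C)C)(c1ccccc1)c1ccccc1)c1c(OCc3ccccc3)cc(OCc3ccccc3)c2c1O[C@H](c1cc(OCc3ccccc3)c(OCc3ccccc3)c(OCc3ccccc3)c1)[C@H](OCc1ccccc1)C2 | intermediate (not isolated)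
11 | (3R)-3-[4-(benzyloxy)-2-hydroxyphenyl]-3-(hexa-O-benzyl-epigallocatechin-8-yl)propanal | O=CC[C@@H](c1c(OCc3ccccc3)cc(OCc3ccccc3)c2c1O[C@H](c1cc(OCc3ccccc3)c(OCc3ccccc3)c(OCc3ccccc3)c1)[C@H](OCc1ccccc1)C2)c1ccc(OCc2ccccc2)cc1O | intermediate (not isolated)
12 | (4R)-7-(benzyloxy)-4-(hexa-O-benzyl-epigallocatechin-8-yl)chroman-2-ol, C2 anomer mixture | OC1C[C@@H](c2c(OCc3ccccc3)cc(OCc3ccccc3)c3c2O[C@H](c2cc(OCc4ccccc4)c(OCc4ccccc4)c(OCc4ccccc4)c2)[C@H](OCc2ccccc2)C3)c2ccc(OCc3ccccc3)cc2O1 | intermediate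
13 | (4R)-7-(benzyloxy)-4-(hexa-O-benzyl-epigallocatechin-8-yl)chroman-2-yl acetate, C2 anomer mixture | CC(=O)OC1C[C@@H](c2c(OCc3ccccc3)cc(OCc3ccccc3)c3c2O[C@H](c2cc(OCc4ccccc4)c(OCc4ccccc4)c(OCc4ccccc4)c2)[C@H](OCc2ccccc2)C3)c2ccc(OCc3ccccc3)cc2O1 | intermediate
14 | 4-(benzyloxy)phenylboronic acid | OB(O)c1ccc(OCc2ccccc2)cc1 | starting material
15 | potassium [4-(benzyloxy)phenyl]trifluoroborate | [K+].F[B-](F)(F)c1ccc(OCc2ccccc2)cc1 | intermediate
16 | (4R)-7-(benzyloxy)-4-(hexa-O-benzyl-epigallocatechin-8-yl)-3,4-dihydrochromenylium (C2 oxocarbenium ion) | [O+]1=CC[C@@H](c2c(OCc3ccccc3)cc(OCc3ccccc3)c3c2O[C@H](c2cc(OCc4ccccc4)c(OCc4ccccc4)c(OCc4ccccc4)c2)[C@H](OCc2ccccc2)C3)c2ccc(OCc3ccccc3)cc21 | intermediate (not isolated)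
17 | (2S,4R)-7-(benzyloxy)-2-[4-(benzyloxy)phenyl]-4-(hexa-O-benzyl-epigallocatechin-8-yl)chroman | C(c1ccccc1)Oc1ccc([C@@H]2C[C@@H](c3c(OCc5ccccc5)cc(OCc5ccccc5)c4c3O[C@H](c3cc(OCc5ccccc5)c(OCc5ccccc5)c(OCc5ccccc5)c3)[C@H](OCc3ccccc3)C4)c3ccc(OCc4ccccc4)cc3O2)cc1 | intermediate
18 | (2R,3R)-8-[(2S,4R)-7-hydroxy-2-(4-hydroxyphenyl)chroman-4-yl]-2-(3,4,5-trihydroxyphenyl)chroman-3,5,7-triol | Oc1ccc([C@@H]2C[C@@H](c3c(O)cc(O)c4c3O[C@H](c3cc(O)c(O)c(O)c3)[C@H](O)C4)c3ccc(O)cc3O2)cc1 | target

**Totals.** Total step count: 10. Longest linear sequence: 8 steps (steps 1, 2, 3, 4, 6, 7, 9, 10).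

**Steps most likely to fail**

Step 6. What may go wrong:
- slow boron-to-carbon transfer from the di-ortho-substituted boronate, with protodeboronation taking over;
- weak face selectivity if the chiral boronic acid and the catalyst are mismatched;
- aryl transfer to the carbonyl carbon after alkene isomerisation, leading to a 2-aryl-2H-chromene.

Fallback, setting out from bromide 4 and aldehyde 8 and returning at lactol 12: an auxiliary-controlled organocopper conjugate addition replaces the boronate transfer. Aldehyde 8 is silylated (t-BuMe2SiCl, imidazole, DMF) to 4-(benzyloxy)-2-(tert-butyldimethylsilyloxy)benzaldehyde F1. Wittig olefination with the stabilised ylide (R)-4-phenyl-3-[(triphenylphosphoranylidene)acetyl]oxazolidin-2-one gives the E-configured N-enoyl oxazolidinone F2. Aryllithium 5 (from 4, n-BuLi, −78 °C) is transmetalated with MgBr2·OEt2 and CuBr·SMe2 and added to F2 at −40 °C. Attack on the magnesium-chelated s-cis imide anti to the 4-phenyl group should give the (3R) conjugate adduct F3. Bu4NF then frees the phenoxide, which lactonises onto the imide and expels the auxiliary to give the (4R) dihydrocoumarin F4. Reduction with i-Bu2AlH (toluene, −78 °C) leads to 12.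

Step 9. What may go wrong:
- poor facial selectivity at C2;
- loss of a proton from the cation to give the 4H-chromene;
- capture of the cation by C6 of the lower ring A or by a neighbouring benzyloxy oxygen;
- acid-induced cleavage of the C4–C8 bond.

Fallback, setting out from lactol 12 and returning at 17: the C2 aryl group is introduced as a carbanion and ring C is closed afterwards. Lactol 12 reacts through its open hydroxy-aldehyde form with 4-(benzyloxy)phenylmagnesium bromide (3 equiv, THF, 0 °C) to give the phenol diol F5 as a pair of carbinol epimers. MnO2 (CH2Cl2, rt) oxidises the benzylic alcohol to the aryl ketone F6. Corey–Bakshi–Shibata reduction with the (S)-configured B-methyl oxazaborolidine and BH3·SMe2 should give the (1R)-carbinol F7. Mitsunobu etherification (PPh3, diisopropyl azodicarboxylate, THF, 0 °C) then forms the O1–C2 bond with inversion and delivers the (2S,4R) compound 17.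

Step 4. What may go wrong:
- benzylic metalation or butylation competing with clean exchange;
- protodeboronation of the 2,6-dioxygenated arylboronic acid during work-up and isolation.

Fallback, setting out from bromide 4 and returning at 7: Miyaura borylation (B2pin2, Pd(OAc)2, SPhos, KOAc, dioxane, 90 °C) avoids the organolithium and gives the chromatographable pinacol boronate F8. Oxidative removal of the diol (NaIO4, NH4OAc, acetone/H2O, rt) then releases boronic acid 7 just before use.

**Further compounds**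

F1 | step 6 | 4-(benzyloxy)-2-(tert-butyldimethylsilyloxy)benzaldehyde | O=Cc1ccc(OCc2ccccc2)cc1O[Si](C)(C)C(C)(C)C
F2 | step 6 | (R)-3-{(E)-3-[4-(benzyloxy)-2-(tert-butyldimethylsilyloxy)phenyl]acryloyl}-4-phenyloxazolidin-2-one | CC(C)(C)[Si](C)(C)Oc1cc(OCc2ccccc2)ccc1/C=C/C(=O)N1[C@H](c2ccccc2)COC1=O
F3 | step 6 | (R)-3-{(3R)-3-[4-(benzyloxy)-2-(tert-butyldimethylsilyloxy)phenyl]-3-(hexa-O-benzyl-epigallocatechin-8-yl)propanoyl}-4-phenyloxazolidin-2-one | CC(C)(C)[Si](C)(C)Oc1cc(OCc2ccccc2)ccc1[C@H](c1c(OCc3ccccc3)cc(OCc3ccccc3)c2c1O[C@H](c1cc(OCc3ccccc3)c(OCc3ccccc3)c(OCc3ccccc3)c1)[C@H](OCc1ccccc1)C2)CC(=O)N1[C@H](c2ccccc2)COC1=O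
F4 | step 6 | (4R)-7-(benzyloxy)-4-(hexa-O-benzyl-epigallocatechin-8-yl)chroman-2-one | O=C1C[C@@H](c2c(OCc3ccccc3)cc(OCc3ccccc3)c3c2O[C@H](c2cc(OCc4ccccc4)c(OCc4ccccc4)c(OCc4ccccc4)c2)[C@H](OCc2ccccc2)C3)c2ccc(OCc3ccccc3)cc2O1
F5 | step 9 | (3R)-1-[4-(benzyloxy)phenyl]-3-[4-(benzyloxy)-2-hydroxyphenyl]-3-(hexa-O-benzyl-epigallocatechin-8-yl)propan-1-ol, C1 epimers | OC(C[C@@H](c1c(OCc3ccccc3)cc(OCc3ccccc3)c2c1O[C@H](c1cc(OCc3ccccc3)c(OCc3ccccc3)c(OCc3ccccc3)c1)[C@H](OCc1ccccc1)C2)c1ccc(OCc2ccccc2)cc1O)c1ccc(OCc2ccccc2)cc1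
F6 | step 9 | (3R)-1-[4-(benzyloxy)phenyl]-3-[4-(benzyloxy)-2-hydroxyphenyl]-3-(hexa-O-benzyl-epigallocatechin-8-yl)propan-1-one | O=C(C[C@@H](c1c(OCc3ccccc3)cc(OCc3ccccc3)c2c1O[C@H](c1cc(OCc3ccccc3)c(OCc3ccccc3)c(OCc3ccccc3)c1)[C@H](OCc1ccccc1)C2)c1ccc(OCc2ccccc2)cc1O)c1ccc(OCc2ccccc2)cc1
F7 | step 9 | (1R,3R)-1-[4-(benzyloxy)phenyl]-3-[4-(benzyloxy)-2-hydroxyphenyl]-3-(hexa-O-benzyl-epigallocatechin-8-yl)propan-1-ol | O[C@H](C[C@@H](c1c(OCc3ccccc3)cc(OCc3ccccc3)c2c1O[C@H](c1cc(OCc3ccccc3)c(OCc3ccccc3)c(OCc3ccccc3)c1)[C@H](OCc1ccccc1)C2)c1ccc(OCc2ccccc2)cc1O)c1ccc(OCc2ccccc2)cc1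
F8 | step 4 | 2-(hexa-O-benzyl-epigallocatechin-8-yl)-4,4,5,5-tetramethyl-1,3,2-dioxaborolane | CC1(C)OB(OC1(C)C)c1c(OCc3ccccc3)cc(OCc3ccccc3)c2c1O[C@H](c1cc(OCc3ccccc3)c(OCc3ccccc3)c(OCc3ccccc3)c1)[C@H](OCc1ccccc1)C2
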